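**Plan**
The target is the C2-symmetric (2R,3S,2'R,3'S) isomer, 2,3-trans in both halves. The retrosynthesis cuts the four O-benzyl bonds, then the C3–C3' bond (two enol carbons of like polarity, joined oxidatively on a silicon tether), leaving two molecules of one (R)-flavanone.
In that flavanone C2 is benzylic, bound to the ring oxygen O1 and 1,3 to the C4 ketone (a homoenolate relation). The pyranone ring (O1, C2, C3, C4, C4a, C8a) is therefore traced back to the furan ring (O1, C2, C4, C4a, C8a) of a cyclopropa[b]benzofuranol in which C2 and C4 are bonded and C3 is the cyclopropane CH2.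
That cyclopropane comes from enantioselective, dearomatising CH2 transfer to the C2=C3 bond of a 2-aryl-3-siloxybenzofuran, made from a commercial deoxybenzoin.
Forward order: benzylation, bromination and furanone closure, enol silylation, cyclopropanation, ring expansion to the six-membered ring, silyl bis-enol ether, oxidative C3–C3' coupling, hydrogenolysis.
Stereochemistry: C2 from the ligand-controlled cyclopropanation, passed on with inversion in the ring expansion; C3 and C3' from C2 (bond formation anti to the C2 aryl group in both halves).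

Key step: step 5

Remark: for the dipeptide-controlled cyclopropanation on this enol ether, the ligand enantiomer that gives the (1aS,6bS) series is chosen by trial.

**Route**

Step 1
Reactants: 1 1-(2,4-dihydroxyphenyl)-2-(4-hydroxyphenyl)ethan-1-one
Product: 2 1-[4-(benzyloxy)-2-hydroxyphenyl]-2-[4-(benzyloxy)phenyl]ethan-1-one
Conditions: BnBr (2.1 equiv), K2CO3, acetone, reflux
Reagents that add atoms: benzyl bromide, BrCc1ccccc1
Why: Williamson ether synthesis in which the 2-hydroxyl, hydrogen-bonded to the ketone, stays free while the two other phenols are benzylated; benzyl ethers survive all later steps and leave under neutral hydrogenolysis.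

Step 2
Reactants: 2 1-[4-(benzyloxy)-2-hydroxyphenyl]-2-[4-(benzyloxy)phenyl]ethan-1-one
Product: 4 6-(benzyloxy)-2-[4-(benzyloxy)phenyl]-1-benzofuran-3(2H)-one, via bromo ketone 3 (not isolated)
Conditions: CuBr2 (2.1 equiv), EtOAc–CHCl3, reflux; then NaOAc, EtOH, 25 °C, argon
Reagents that add atoms: none
Why: α-bromination of the aryl ketone at the doubly activated benzylic methylene, then intramolecular Williamson etherification (5-exo-tet) by the ortho phenol should close the furanone ring; C2 of 4 is configurationally labile, which does not matter because it becomes sp2 in step 3.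

Step 3
Reactants: 4 6-(benzyloxy)-2-[4-(benzyloxy)phenyl]-1-benzofuran-3(2H)-one
Product: 5 {6-(benzyloxy)-2-[4-(benzyloxy)phenyl]-1-benzofuran-3-yl}oxy(trimethyl)silane
Conditions: TMSOTf, Et3N, CH2Cl2, 0 °C, argon
Reagents that add atoms: trimethylsilyl trifluoromethanesulfonate, C[Si](C)(C)OS(=O)(=O)C(F)(F)F
Why: O-silylation of the enol form (silyl enol ether formation), driven by aromatisation to the benzofuran, should give the electron-rich C2=C3 bond flanked by both oxygen donors.

Step 4
Reactants: 5 {6-(benzyloxy)-2-[4-(benzyloxy)phenyl]-1-benzofuran-3-yl}oxy(trimethyl)silane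
Product: 6 (1aS,6bS)-4-(benzyloxy)-1a-[4-(benzyloxy)phenyl]-6b-[(trimethylsilyl)oxy]-1a,6b-dihydro-1H-cyclopropa[b][1]benzofuran
Conditions: Et2Zn, CH2I2, N-Boc-valylproline methyl ester (0.25 equiv; residues of like configuration, enantiomer as required for 6), CH2Cl2, −40 to 0 °C
Reagents that add atoms: diiodomethane, ICI
Why: Proposed new method: the (iodomethyl)zinc carbenoid bound to the dipeptide should transfer CH2 in a concerted butterfly-type step to the benzofuran C2=C3 bond, a tetrasubstituted silyl enol ether pushed by O1 and the siloxy group within the weakly aromatic furan ring, so that the flat heteroarene is dearomatised to the necessarily cis-fused cyclopropane with C1a and C6b set together by ligand-controlled facial selection; the closest known reaction type is the dipeptide-promoted enantioselective Simmons–Smith cyclopropanation of aryl silyl enol ethers, which has not been shown on a benzofuran C2=C3 bond.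

Step 5
Reactants: 6 (1aS,6bS)-4-(benzyloxy)-1a-[4-(benzyloxy)phenyl]-6b-[(trimethylsilyl)oxy]-1a,6b-dihydro-1H-cyclopropa[b][1]benzofuran
Product: 8 (2R)-7-(benzyloxy)-2-[4-(benzyloxy)phenyl]-2,3-dihydro-4H-chromen-4-one, via cyclopropanol 7 (not isolated)
Conditions: K2CO3 (0.2 equiv), MeOH–THF, −20 to 0 °C; AcOH quench
Reagents that add atoms: none
Why: Methanolysis of the silyl ether gives the cyclopropoxide of 7, whose ring-fusion bond C6b–C1a (shared by the cyclopropane and the five-membered oxygen ring) breaks while methanol protonates C1a from the rear, so the five-membered ring grows by one carbon into the pyranone (the former carbenoid CH2 becomes C3, the carbinol carbon becomes the C4 ketone). The closest known reaction types are the base-induced homoenolate opening of 2-arylcyclopropanols, which cleaves toward the benzylic carbon with inversion, and the one-carbon ring expansion of bicyclic siloxycyclopropanes made from cyclic silyl enol ethers. No ring is closed by a new bond; the six-membered ring arises by scission of the zero-atom bridge of the 2-oxabicyclo[3.1.0]hexane core. The new stereocentre C2 is controlled by the configuration of C1a (1aS should give 2R through invertive protonation). The step needs cleavage of the internal bond and not of the external C6b–C1 bond, which is secured because only the internal cleavage leads to a carbanion stabilised by the aryl group and the aryloxy oxygen. It also needs the product not to racemise by base-induced opening to the chalcone, which catalytic carbonate, low temperature and the acid quench are meant to prevent.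

Step 6
Reactants: 8 (2R)-7-(benzyloxy)-2-[4-(benzyloxy)phenyl]-2,3-dihydro-4H-chromen-4-one (two equivalents)
Product: 9 bis({(2R)-7-(benzyloxy)-2-[4-(benzyloxy)phenyl]-2H-chromen-4-yl}oxy)di(propan-2-yl)silane
Conditions: iPr2Si(OTf)2 (0.5 equiv), Et3N, CH2Cl2, −78 to 0 °C
Reagents that add atoms: di(propan-2-yl)silanediyl bis(trifluoromethanesulfonate), CC(C)[Si](OS(=O)(=O)C(F)(F)F)(OS(=O)(=O)C(F)(F)F)C(C)C
Why: soft enolisation (silyl triflate and amine) should form both silyl enol ethers on one silicon without a free metal enolate, which could open to the chalcone by E1cB and racemise C2; the silicon tether holds the two identical halves together for the coupling.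

Step 7
Reactants: 9 bis({(2R)-7-(benzyloxy)-2-[4-(benzyloxy)phenyl]-2H-chromen-4-yl}oxy)di(propan-2-yl)silane
Product: 10 (2R,2'R,3S,3'S)-7,7'-bis(benzyloxy)-2,2'-bis[4-(benzyloxy)phenyl]-2,2',3,3'-tetrahydro-4H,4'H-[3,3'-bichromene]-4,4'-dione
Conditions: (NH4)2Ce(NO3)6 (2.2 equiv), NaHCO3, MeCN–EtCN, −10 °C
Reagents that add atoms: none
Why: silicon-tethered oxidative enol ether coupling, in which one-electron oxidation of one enol ether gives a radical cation that is attacked intramolecularly by the second enol carbon (union of two carbons of like polarity) before a second oxidation and loss of silicon give the 1,4-diketone; each C3 should be attacked anti to its neighbouring C2 aryl group, and since both halves are (R) this gives the 2,3-trans, 2',3'-trans (3S,3'S) isomer.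

Step 8
Reactants: 10 (2R,2'R,3S,3'S)-7,7'-bis(benzyloxy)-2,2'-bis[4-(benzyloxy)phenyl]-2,2',3,3'-tetrahydro-4H,4'H-[3,3'-bichromene]-4,4'-dione
Product: 11 (2R,2'R,3S,3'S)-7,7'-dihydroxy-2,2'-bis(4-hydroxyphenyl)-2,2',3,3'-tetrahydro-4H,4'H-[3,3'-bichromene]-4,4'-dione (target)
Conditions: H2 (1 atm), Pd/C, EtOAc–MeOH, 25 °C
Reagents that add atoms: none
Why: hydrogenolysis of the four benzyl ethers under neutral conditions should free the phenols without enolising C3/C3' or opening the pyranone rings at C2/C2', which becomes easy under base once the 4'-phenols are free.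

**Compound list**
1 | 1-(2,4-dihydroxyphenyl)-2-(4-hydroxyphenyl)ethan-1-one | O=C(Cc1ccc(O)cc1)c1ccc(O)cc1O | starting material
2 | 1-[4-(benzyloxy)-2-hydroxyphenyl]-2-[4-(benzyloxy)phenyl]ethan-1-one | O=C(Cc1ccc(OCc2ccccc2)cc1)c1ccc(OCc2ccccc2)cc1O | intermediate
3 | 1-[4-(benzyloxy)-2-hydroxyphenyl]-2-[4-(benzyloxy)phenyl]-2-bromoethan-1-one | O=C(C(Br)c1ccc(OCc2ccccc2)cc1)c1ccc(OCc2ccccc2)cc1O | intermediate (not isolated)
4 | 6-(benzyloxy)-2-[4-(benzyloxy)phenyl]-1-benzofuran-3(2H)-one | O=C1C(c2ccc(OCc3ccccc3)cc2)Oc2cc(OCc3ccccc3)ccc21 | intermediate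
5 | {6-(benzyloxy)-2-[4-(benzyloxy)phenyl]-1-benzofuran-3-yl}oxy(trimethyl)silane | C[Si](C)(C)Oc1c(-c2ccc(OCc3ccccc3)cc2)oc2cc(OCc3ccccc3)ccc12 | intermediate
6 | (1aS,6bS)-4-(benzyloxy)-1a-[4-(benzyloxy)phenyl]-6b-[(trimethylsilyl)oxy]-1a,6b-dihydro-1H-cyclopropa[b][1]benzofuran | C[Si](C)(C)O[C@]12C[C@@]1(c1ccc(OCc3ccccc3)cc1)Oc1cc(OCc3ccccc3)ccc21 | intermediate
7 | (1aS,6bS)-4-(benzyloxy)-1a-[4-(benzyloxy)phenyl]-1,1a-dihydro-6bH-cyclopropa[b][1]benzofuran-6b-ol (formed as its alkoxide) | O[C@]12C[C@@]1(c1ccc(OCc3ccccc3)cc1)Oc1cc(OCc3ccccc3)ccc21 | intermediate (not isolated)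
8 | (2R)-7-(benzyloxy)-2-[4-(benzyloxy)phenyl]-2,3-dihydro-4H-chromen-4-one | O=C1C[C@H](c2ccc(OCc3ccccc3)cc2)Oc2cc(OCc3ccccc3)ccc21 | intermediate
9 | bis({(2R)-7-(benzyloxy)-2-[4-(benzyloxy)phenyl]-2H-chromen-4-yl}oxy)di(propan-2-yl)silane | CC(C)[Si](C(C)C)(OC1=C[C@H](c2ccc(OCc3ccccc3)cc2)Oc2cc(OCc3ccccc3)ccc21)OC1=C[C@H](c2ccc(OCc3ccccc3)cc2)Oc2cc(OCc3ccccc3)ccc21 | intermediate
10 | (2R,2'R,3S,3'S)-7,7'-bis(benzyloxy)-2,2'-bis[4-(benzyloxy)phenyl]-2,2',3,3'-tetrahydro-4H,4'H-[3,3'-bichromene]-4,4'-dione | O=C1c2ccc(OCc3ccccc3)cc2O[C@@H](c2ccc(OCc3ccccc3)cc2)[C@@H]1[C@@H]1C(=O)c2ccc(OCc3ccccc3)cc2O[C@H]1c1ccc(OCc2ccccc2)cc1 | intermediate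
11 | (2R,2'R,3S,3'S)-7,7'-dihydroxy-2,2'-bis(4-hydroxyphenyl)-2,2',3,3'-tetrahydro-4H,4'H-[3,3'-bichromene]-4,4'-dione | O=C1c2ccc(O)cc2O[C@@H](c2ccc(O)cc2)[C@@H]1[C@@H]1C(=O)c2ccc(O)cc2O[C@H]1c1ccc(O)cc1 | target

**Count and risks**
Total steps: 8. Longest linear sequence: 8 steps (1 to 11).

Steps most likely to fail:

Step 4. The tetrasubstituted enol ether inside the furan ring may react sluggishly with the zinc carbenoid, or the ligand may give poor facial selection. The fallback sets out from 4 and uses known chemistry. C-alkylation of the enolate of 4 with CH2Br2 (NaH, DMPU–THF) should give 6-(benzyloxy)-2-[4-(benzyloxy)phenyl]-2-(bromomethyl)-1-benzofuran-3(2H)-one F1. A Dowd–Beckwith radical ring expansion (Bu3SnH added slowly, AIBN, benzene, 80 °C) then proceeds by 3-exo attack of the primary radical on the ketone, β-scission to the benzylic α-aryloxy radical and hydrogen transfer, and should give the racemic flavanone F2. Preparative chromatography on a chiral cellulose carbamate phase separates the (R) enantiomer, and the route is rejoined at 8.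

Step 5. Configuration at C2 may be lost if the benzylic carbanion becomes free before protonation, or if base reopens the product to the chalcone. The fallback sets out from 6, whose configuration is then irrelevant. Oxidative opening with FeCl3 in DMF at 0 °C (alkoxy radical, β-scission of the same internal bond, chlorine transfer) should give the 2-chloro ketone F3. NaOAc in MeOH eliminates HCl to the flavone F4. Enantioselective conjugate reduction with copper hydride (Cu(OAc)2, DTBM-SEGPHOS in the enantiomeric form that delivers the (R) product, (EtO)2MeSiH, t-BuOH, toluene) then sets C2 under catalyst control, and the route is rejoined at 8.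

Step 7. Tetravalent cerium may also oxidise the electron-rich aryl ethers, or the tether may allow attack syn to a C2 aryl group. The fallback sets out from 8. Silylation (TMSOTf, Et3N, CH2Cl2) should give the mono enol ether F5. Treatment with PhIO and BF3·OEt2 in CH2Cl2 at −40 °C turns one enol ether into an α-keto iodonium electrophile that is attacked by a second enol ether (polar umpolung coupling in place of the radical cation). Any 2,3-cis half is then epimerised at C3 through the enol with catalytic p-TsOH in CH2Cl2, which leaves C2 untouched, and the route is rejoined at 10.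

**Further compounds**
F1 | step 4 | 6-(benzyloxy)-2-[4-(benzyloxy)phenyl]-2-(bromomethyl)-1-benzofuran-3(2H)-one | O=C1C(CBr)(c2ccc(OCc3ccccc3)cc2)Oc2cc(OCc3ccccc3)ccc21
F2 | step 4 | rac-7-(benzyloxy)-2-[4-(benzyloxy)phenyl]-2,3-dihydro-4H-chromen-4-one | O=C1CC(c2ccc(OCc3ccccc3)cc2)Oc2cc(OCc3ccccc3)ccc21
F3 | step 5 | 7-(benzyloxy)-2-[4-(benzyloxy)phenyl]-2-chloro-2,3-dihydro-4H-chromen-4-one | O=C1CC(Cl)(c2ccc(OCc3ccccc3)cc2)Oc2cc(OCc3ccccc3)ccc21
F4 | step 5 | 7-(benzyloxy)-2-[4-(benzyloxy)phenyl]-4H-chromen-4-one | O=c1cc(-c2ccc(OCc3ccccc3)cc2)oc2cc(OCc3ccccc3)ccc12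
F5 | step 7 | {[(2R)-7-(benzyloxy)-2-[4-(benzyloxy)phenyl]-2H-chromen-4-yl]oxy}(trimethyl)silane | C[Si](C)(C)OC1=C[C@H](c2ccc(OCc3ccccc3)cc2)Oc2cc(OCc3ccccc3)ccc21
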